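**Retrosynthetic overview**

1. The 15,16-lactone comes from oxidation of a lactol. The oxolane (O, C9, C11, C12, C13) comes from 5-exo opening of an 8β,9β-epoxy-7-ketone at C9 by the C13 tertiary hydroxyl, which sets the trans C9–O / C8–OH pair.
2. The epoxy ketone comes from a 7-oxo-Δ8 enone (reduction, hydroxyl-directed epoxidation, reoxidation). The enone comes from 1,2-addition of a C11–C16 alkyllithium (C13 set by Sharpless epoxidation) to the C9 ketone of 11-nordrim-7-en-9-one, then oxidative 1,3-transposition.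
3. Ring A is disconnected at C3–C4. The feature used is that ring B (C5–C10) with its C8 methyl, its C9 oxygen and the gem-dimethyl carbon C4 on C5 is (R)-carvone (carbonyl = C9, isopropenyl carbon = C4), so ring A lacks only C1–C3 and the C3–C4 bond.
4. That bond is made by protonating the isopropenyl group to the C4 cation and trapping it at the silicon-bearing carbon C3 of a Z-vinylsilane arm. The arm is installed, after a methyl group, by enolate alkylation at the carvone α′ carbon (C10).
5. Ring order: B (carvone) → A (key step) → oxolane (closed together with the lactol) → lactone.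

Key step: step 5

Remark: positions are given in labdane numbering (C15 = lactone carbonyl, C16 = lactone CH2O); the C9 carbinol formed in the organolithium addition is drawn as the expected 9β-alcohol, but either epimer serves because this centre is erased in the following step.

**Route**

Step 1
Reactants: 1 3-(trimethylsilyl)prop-2-yn-1-ol
Product: 2 (Z)-3-(trimethylsilyl)prop-2-en-1-ol
Conditions: H2 (1 atm), Ni(OAc)2·4H2O/NaBH4 (P-2 nickel boride, 5 mol%), ethylenediamine, EtOH, rt
Reagents that add atoms: none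
Why: cis-semihydrogenation of the silylalkyne on nickel boride delivers both hydrogens to one face and stops at the alkene, which fixes the Z geometry needed in step 5.

Step 2
Reactants: 2 (Z)-3-(trimethylsilyl)prop-2-en-1-ol
Product: 3 (Z)-(3-bromoprop-1-en-1-yl)trimethylsilane
Conditions: CBr4, PPh3, CH2Cl2, 0 °C
Reagents that add atoms: carbon tetrabromide BrC(Br)(Br)Br
Why: Appel bromination displaces the activated primary allylic oxygen by SN2 at CH2 under near-neutral conditions, so the Z-vinylsilane should be neither isomerised nor desilylated.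

Step 3
Reactants: 4 (R)-carvone
Product: 6 (5R,6S)-2,6-dimethyl-5-(prop-1-en-2-yl)cyclohex-2-en-1-one (trans-6-methylcarvone), via carvone lithium dienolate 5 (not isolated)
Conditions: LiN(iPr)2, THF, −78 °C; MeI, −78 → 0 °C
Reagents that add atoms: iodomethane CI
Why: kinetic deprotonation occurs at the α′ CH2 and the cross-conjugated enolate is C-methylated mainly anti to the isopropenyl group; the configuration of this carbon does not matter because it is re-enolised in step 4.

Step 4
Reactants: 6 trans-6-methylcarvone; 3 (Z)-(3-bromoprop-1-en-1-yl)trimethylsilane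
Product: 8 (5S,6S)-2,6-dimethyl-5-(prop-1-en-2-yl)-6-[(Z)-3-(trimethylsilyl)prop-2-en-1-yl]cyclohex-2-en-1-one (silylallyl arm trans to isopropenyl), via lithium enolate 7 (not isolated)
Conditions: LiN(iPr)2, THF, −78 → 0 °C; DMPU, then 3, −78 °C → rt
Reagents that add atoms: none
Why: enolate alkylation with the reactive allylic bromide (SN2 at CH2, Z geometry kept) should occur on the face opposite the adjacent isopropenyl group, which sets the quaternary carbon (later C10) with the new arm trans to isopropenyl.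

Step 5
Reactants: 8 silylallyl methylcarvone
Product: 9 (4aS,8aS)-2,5,5,8a-tetramethyl-4a,5,8,8a-tetrahydronaphthalen-1(4H)-one (trans-fused 11-nordrima-2,7-dien-9-one)
Conditions: HNTf2 (20 mol%), (CF3)2CHOH/CH2Cl2 (1:1), 0 °C; aq. NaHCO3
Reagents that add atoms: none
Why: The strong Brønsted acid protonates the 1,1-disubstituted isopropenyl alkene (the enone is only reversibly O-protonated) to the tertiary C4 cation, which is captured at the silicon-bearing carbon C3 of the vinylsilane to form C3–C4; the resulting C2 cation is stabilised by the β C–Si bond, and Me3Si is then lost to the fluoro alcohol to leave the C2=C3 alkene and return the proton. The closest known reaction type is the vinylsilane-terminated cation–olefin cyclisation (ipso-substitution of a vinylsilane by a tertiary carbocation). Ring A closes in the 6-endo mode with respect to the vinylsilane through a chair transition state with the C10 methyl axial and the two arms on C5 and C10 equatorial. No new stereocentre is formed: C5 comes from carvone and C10 from step 4, and their trans arrangement allows only the trans ring fusion. The step needs chemoselective protonation (the 1,1-disubstituted alkene is far more basic than the 1,2-disubstituted vinylsilane), six- rather than five-membered closure (the β-silicon effect directs attack to C3) and a cis ring alkene (the Z geometry, because ipso-substitution proceeds with retention).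

Step 6
Reactants: 9 11-nordrima-2,7-dien-9-one
Product: 10 (4aS,8aS)-2,5,5,8a-tetramethyl-4a,5,6,7,8,8a-hexahydronaphthalen-1(4H)-one (11-nordrim-7-en-9-one)
Conditions: H2 (3 atm), RhCl(PPh3)3 (5 mol%), benzene, rt
Reagents that add atoms: none
Why: homogeneous hydrogenation with RhCl(PPh3)3 reduces the cis-disubstituted ring A alkene much faster than the trisubstituted conjugated alkene of the enone, and no stereocentre is formed.

Step 7
Reactants: 11 3-bromobut-3-en-1-ol
Product: 12 [(3-bromobut-3-en-1-yl)oxy](tert-butyl)diphenylsilane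
Conditions: TBDPSCl, imidazole, CH2Cl2, 0 °C → rt
Reagents that add atoms: tert-butyl(chloro)diphenylsilane CC(C)(C)[Si](Cl)(c1ccccc1)c1ccccc1
Why: standard silylation of a primary alcohol gives an ether that should survive the organolithium, titanium, copper and mild-acid conditions of steps 8–11.

Step 8
Reactants: 12 bromoalkene silyl ether
Product: 14 2-[2-(tert-butyldiphenylsilyloxy)ethyl]prop-2-en-1-ol, via vinyllithium 13 (not isolated)
Conditions: t-BuLi (2.1 equiv), Et2O, −78 °C; (CH2O)n, −78 °C → rt; H2O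
Reagents that add atoms: formaldehyde (as paraformaldehyde) C=O
Why: bromine–lithium exchange gives the 2-lithioalkene, which adds to formaldehyde to give the 2-substituted primary allylic alcohol required for asymmetric epoxidation.

Step 9
Reactants: 14 2-substituted allylic alcohol
Product: 15 {(2R)-2-[2-(tert-butyldiphenylsilyloxy)ethyl]oxiran-2-yl}methanol
Conditions: Ti(OiPr)4 (10 mol%), D-(−)-diethyl tartrate (12 mol%), t-BuOOH, 4 Å MS, CH2Cl2, −20 °C
Reagents that add atoms: tert-butyl hydroperoxide CC(C)(C)OO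
Why: Sharpless asymmetric epoxidation of a 2-substituted primary allylic alcohol, in which the D-(−)-tartrate ligand directs oxygen to the face giving the 2R epoxide, so that the future C13 is set by reagent control.

Step 10
Reactants: 15 epoxy alcohol
Product: 16 (2R)-2-[2-(tert-butyldiphenylsilyloxy)ethyl]pent-4-ene-1,2-diol
Conditions: CH2=CHMgBr (3.5 equiv), CuI (15 mol%), THF, −40 → −10 °C; aq. NH4Cl
Reagents that add atoms: vinylmagnesium bromide C=C[Mg]Br
Why: copper-catalysed Grignard opening occurs by SN2 attack at the unsubstituted epoxide CH2, so the tertiary C–O bond and the configuration set in step 9 are untouched.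

Step 11
Reactants: 16 diol
Product: 17 (4R)-4-allyl-4-[2-(tert-butyldiphenylsilyloxy)ethyl]-2,2-dimethyl-1,3-dioxolane
Conditions: Me2C(OMe)2, PPTS (cat.), CH2Cl2, rt
Reagents that add atoms: 2,2-dimethoxypropane COC(C)(C)OC
Why: acid-catalysed transketalisation ties the tertiary and primary hydroxyls into one dioxolane, which masks both through the organolithium and oxidation steps.

Step 12
Reactants: 17 silyl ether ketal
Product: 18 2-[(4R)-4-allyl-2,2-dimethyl-1,3-dioxolan-4-yl]ethan-1-ol
Conditions: Bu4NF, THF, rt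
Reagents that add atoms: none
Why: fluoride cleaves the Si–O bond selectively, the ketal and the alkene being inert.

Step 13
Reactants: 18 primary alcohol
Product: 19 (4R)-4-allyl-4-(2-iodoethyl)-2,2-dimethyl-1,3-dioxolane
Conditions: I2, PPh3, imidazole, CH2Cl2, 0 °C → rt
Reagents that add atoms: iodine [I][I]
Why: Appel-type iodination of the primary alcohol via its alkoxyphosphonium salt proceeds by SN2 under imidazole buffering, so the acid-sensitive ketal should survive.

Step 14
Reactants: 19 iodide; 10 11-nordrim-7-en-9-one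
Product: 21 9-{2-[(4S)-4-allyl-2,2-dimethyl-1,3-dioxolan-4-yl]ethyl}-11-nordrim-7-en-9-ol (9β-alcohol expected), via alkyllithium 20 (not isolated)
Conditions: 19, t-BuLi (2.1 equiv), Et2O/pentane, −78 °C; then 10, −78 → 0 °C; H2O
Reagents that add atoms: none
Why: iodine–lithium exchange gives a primary alkyllithium that adds 1,2 to the C9 ketone, which has no α-hydrogen (C10 quaternary, C8 sp2) and so cannot be enolised at the α position; attack anti to the axial C10 methyl should favour the 9β-alcohol.

Step 15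
Reactants: 21 tertiary allylic alcohol
Product: 22 9-{2-[(4S)-4-allyl-2,2-dimethyl-1,3-dioxolan-4-yl]ethyl}-11-nordrim-8-en-7-one
Conditions: pyridinium chlorochromate ([C5H5NH][CrO3Cl]), 4 Å MS, CH2Cl2, rt
Reagents that add atoms: pyridinium chlorochromate [O-][Cr](=O)(=O)Cl.c1cc[nH+]cc1
Why: Babler–Dauben oxidative transposition, in which the chromate ester of the tertiary allylic alcohol undergoes a [3,3] shift to the secondary C7 chromate and is oxidised to the tetrasubstituted enone, removing the C9 carbinol centre.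

Step 16
Reactants: 22 7-oxo-Δ8 enone
Product: 23 9-{2-[(4S)-4-allyl-2,2-dimethyl-1,3-dioxolan-4-yl]ethyl}-11-nordrim-8-en-7β-ol
Conditions: NaBH4, CeCl3·7H2O, MeOH, −78 → −20 °C
Reagents that add atoms: none
Why: Luche 1,2-reduction, with hydride expected to arrive along the pseudoaxial α trajectory of the trans-fused half-chair to give the pseudoequatorial 7β-alcohol (C7 set by substrate control).

Step 17
Reactants: 23 7β-allylic alcohol
Product: 24 8β,9β-epoxy-9-{2-[(4S)-4-allyl-2,2-dimethyl-1,3-dioxolan-4-yl]ethyl}-11-nordriman-7β-ol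
Conditions: VO(acac)2 (5 mol%), t-BuOOH, CH2Cl2, 0 °C → rt
Reagents that add atoms: tert-butyl hydroperoxide CC(C)(C)OO
Why: hydroxyl-directed epoxidation, in which the vanadium alkoxide of the 7β-hydroxyl delivers the bound peroxide oxygen to the same (β) face of the Δ8 alkene, setting C8 and the provisional C9 configuration and leaving the terminal alkene, which has no allylic hydroxyl, untouched.

Step 18
Reactants: 24 epoxy alcohol
Product: 25 8β,9β-epoxy-9-{2-[(4S)-4-allyl-2,2-dimethyl-1,3-dioxolan-4-yl]ethyl}-11-nordriman-7-one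
Conditions: Dess–Martin periodinane, NaHCO3, CH2Cl2, rt
Reagents that add atoms: none
Why: Dess–Martin oxidation of the secondary alcohol under buffered, non-acidic conditions should leave the epoxide, ketal and alkene intact.

Step 19
Reactants: 25 epoxy ketone
Product: 26 8β,9β-epoxy-9-{2-[(4S)-2,2-dimethyl-4-(2-oxoethyl)-1,3-dioxolan-4-yl]ethyl}-11-nordriman-7-one
Conditions: O3, CH2Cl2, −78 °C; PPh3, −78 °C → rt
Reagents that add atoms: ozone [O-][O+]=O
Why: ozonolysis with reductive work-up cleaves the only remaining C=C bond to the C15 aldehyde.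

Step 20
Reactants: 26 epoxy keto aldehyde
Product: 28 (13S)-9α,13:15,16-diepoxy-8β,15-dihydroxylabdan-7-one (lactol; C15 anomers), via epoxy lactol 27 (not isolated)
Conditions: TsOH·H2O (0.2 equiv), THF/H2O (5:1), rt
Reagents that add atoms: none
Why: ketal hydrolysis frees the diol, whose primary C16 hydroxyl is taken up as the five-membered lactol while the tertiary C13 hydroxyl opens the protonated epoxide at the tertiary C9 in 5-exo-tet fashion with inversion (trans-diaxial, Fürst–Plattner), giving 9α-O and retaining the 8β-hydroxyl.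

Step 21
Reactants: 28 lactol
Product: 29 (13S)-9α,13-epoxy-8β-hydroxy-7-oxolabdan-15,16-olide (5S,8R,9S,10S,13S; CNP0208728.2)
Conditions: TEMPO (10 mol%), PhI(OAc)2, CH2Cl2, rt
Reagents that add atoms: none
Why: oxoammonium-mediated oxidation converts the lactol into the γ-lactone, while the tertiary alcohol, the ketone and the ethers cannot be oxidised under these conditions.

**Compound list**

1 | 3-(trimethylsilyl)prop-2-yn-1-ol | C[Si](C)(C)C#CCO | starting material
2 | (Z)-3-(trimethylsilyl)prop-2-en-1-ol | C[Si](C)(C)/C=C\CO | intermediate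
3 | (Z)-(3-bromoprop-1-en-1-yl)trimethylsilane | C[Si](C)(C)/C=C\CBr | intermediate
4 | (R)-carvone | CC1=CC[C@@H](C(C)=C)CC1=O | starting material
5 | lithium dienolate of carvone | CC1=CC[C@@H](C(C)=C)C=C1O[Li] | intermediate
6 | (5R,6S)-2,6-dimethyl-5-(prop-1-en-2-yl)cyclohex-2-en-1-one | CC1=CC[C@@H](C(C)=C)[C@H](C)C1=O | intermediate
7 | lithium enolate of 6-methylcarvone | CC1=CC[C@@H](C(C)=C)C(C)=C1O[Li] | intermediate
8 | (5S,6S)-2,6-dimethyl-5-(prop-1-en-2-yl)-6-[(Z)-3-(trimethylsilyl)prop-2-en-1-yl]cyclohex-2-en-1-one | CC1=CC[C@@H](C(C)=C)[C@](C)(C/C=C\[Si](C)(C)C)C1=O | intermediate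
9 | (4aS,8aS)-2,5,5,8a-tetramethyl-4a,5,8,8a-tetrahydronaphthalen-1(4H)-one | CC1(C)C=CC[C@@]2(C)[C@H]1CC=C(C)C2=O | intermediate
10 | (4aS,8aS)-2,5,5,8a-tetramethyl-4a,5,6,7,8,8a-hexahydronaphthalen-1(4H)-one | CC1(C)CCC[C@@]2(C)[C@H]1CC=C(C)C2=O | intermediate
11 | 3-bromobut-3-en-1-ol | OCCC(Br)=C | starting material
12 | [(3-bromobut-3-en-1-yl)oxy](tert-butyl)diphenylsilane | CC(C)(C)[Si](c1ccccc1)(c1ccccc1)OCCC(Br)=C | intermediate
13 | {4-[tert-butyl(diphenyl)silyloxy]but-1-en-2-yl}lithium | CC(C)(C)[Si](c1ccccc1)(c1ccccc1)OCCC([Li])=C | intermediate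
14 | 2-[2-(tert-butyldiphenylsilyloxy)ethyl]prop-2-en-1-ol | CC(C)(C)[Si](c1ccccc1)(c1ccccc1)OCCC(=C)CO | intermediate
15 | {(2R)-2-[2-(tert-butyldiphenylsilyloxy)ethyl]oxiran-2-yl}methanol | OC[C@]1(CCO[Si](c2ccccc2)(c2ccccc2)C(C)(C)C)CO1 | intermediate
16 | (2R)-2-[2-(tert-butyldiphenylsilyloxy)ethyl]pent-4-ene-1,2-diol | OC[C@@](O)(CC=C)CCO[Si](c1ccccc1)(c1ccccc1)C(C)(C)C | intermediate
17 | (4R)-4-allyl-4-[2-(tert-butyldiphenylsilyloxy)ethyl]-2,2-dimethyl-1,3-dioxolane | CC(C)(C)[Si](c1ccccc1)(c1ccccc1)OCC[C@]1(CC=C)COC(C)(C)O1 | intermediate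
18 | 2-[(4R)-4-allyl-2,2-dimethyl-1,3-dioxolan-4-yl]ethan-1-ol | OCC[C@]1(CC=C)COC(C)(C)O1 | intermediate
19 | (4R)-4-allyl-4-(2-iodoethyl)-2,2-dimethyl-1,3-dioxolane | ICC[C@]1(CC=C)COC(C)(C)O1 | intermediate
20 | [2-(4-allyl-2,2-dimethyl-1,3-dioxolan-4-yl)ethyl]lithium (same spatial arrangement as 19) | [Li]CC[C@]1(CC=C)COC(C)(C)O1 | intermediate
21 | 9-{2-[(4S)-4-allyl-2,2-dimethyl-1,3-dioxolan-4-yl]ethyl}-11-nordrim-7-en-9β-ol | CC1(C)CCC[C@@]2(C)[C@H]1CC=C(C)[C@@]2(O)CC[C@]1(CC=C)COC(C)(C)O1 | intermediate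
22 | 9-{2-[(4S)-4-allyl-2,2-dimethyl-1,3-dioxolan-4-yl]ethyl}-11-nordrim-8-en-7-one | CC1(C)CCC[C@@]2(C)[C@H]1CC(=O)C(C)=C2CC[C@]1(CC=C)COC(C)(C)O1 | intermediate
23 | 9-{2-[(4S)-4-allyl-2,2-dimethyl-1,3-dioxolan-4-yl]ethyl}-11-nordrim-8-en-7β-ol | CC1(C)CCC[C@@]2(C)[C@H]1C[C@H](O)C(C)=C2CC[C@]1(CC=C)COC(C)(C)O1 | intermediate
24 | 8β,9β-epoxy-9-{2-[(4S)-4-allyl-2,2-dimethyl-1,3-dioxolan-4-yl]ethyl}-11-nordriman-7β-ol | CC1(C)CCC[C@@]2(C)[C@H]1C[C@H](O)[C@]3(C)O[C@@]32CC[C@]1(CC=C)COC(C)(C)O1 | intermediate
25 | 8β,9β-epoxy-9-{2-[(4S)-4-allyl-2,2-dimethyl-1,3-dioxolan-4-yl]ethyl}-11-nordriman-7-one | CC1(C)CCC[C@@]2(C)[C@H]1CC(=O)[C@]3(C)O[C@@]32CC[C@]1(CC=C)COC(C)(C)O1 | intermediate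
26 | 8β,9β-epoxy-9-{2-[(4S)-2,2-dimethyl-4-(2-oxoethyl)-1,3-dioxolan-4-yl]ethyl}-11-nordriman-7-one | CC1(C)CCC[C@@]2(C)[C@H]1CC(=O)[C@]3(C)O[C@@]32CC[C@]1(CC=O)COC(C)(C)O1 | intermediate
27 | 8β,9β-epoxy-9-[2-(3,5-dihydroxyoxolan-3-yl)ethyl]-11-nordriman-7-one (epoxy lactol; C15 anomers) | CC1(C)CCC[C@@]2(C)[C@H]1CC(=O)[C@]3(C)O[C@@]32CC[C@@]1(O)COC(O)C1 | intermediate
28 | (13S)-9α,13:15,16-diepoxy-8β,15-dihydroxylabdan-7-one (C15 anomers) | CC1(C)CCC[C@@]2(C)[C@H]1CC(=O)[C@](C)(O)[C@]21CC[C@]2(COC(O)C2)O1 | intermediate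
29 | (13S)-9α,13-epoxy-8β-hydroxy-7-oxolabdan-15,16-olide | CC1(C)CCC[C@@]2(C)[C@H]1CC(=O)[C@](C)(O)[C@]21CC[C@]2(COC(=O)C2)O1 | target

**Step count**

Total: 21 steps. Longest linear sequence: 15 steps (steps 7–21, from 3-bromobut-3-en-1-ol); the carvone branch is 12 steps (steps 3–6 and 14–21).

**Steps most likely to fail**

Step 5. Ring closure may be outrun by protodesilylation of the vinylsilane, or by a 1,2-hydride shift from C5 to the C4 cation followed by proton loss into a conjugated dienone that no longer cyclises. The fallback forms C3–C4 from a C4 radical and sets out from 6, through enolate 7. Alkylation with methyl 2-(bromomethyl)acrylate, anti to the isopropenyl group, would give the acrylate-bearing methylcarvone F1. Hydrogen-atom transfer from an iron hydride (Fe(acac)3, PhSiH3, EtOH/ethylene glycol, 60 °C) to the isopropenyl group then gives the tertiary C4 radical, which adds in Giese fashion to the acrylate CH2 (6-endo) to give the trans-fused ester F2 as C2 epimers. LiOH hydrolysis gives the acid F3. The acid is converted (N-hydroxypyridine-2-thione, DCC) into the thiohydroxamate ester F4 and reduced by Barton decarboxylation (t-BuSH, hν) to 10, where the route is rejoined; step 6 is then not needed.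

Step 17. Oxygen may be delivered to the α face if shielding by the C10 methyl overrides the direction by the pseudoequatorial 7β-hydroxyl, or hydride delivery in step 16 may leave the directing hydroxyl on the wrong face. The fallback inverts the facial logic and sets out from 23. N-Bromosuccinimide in aqueous THF would place the bromonium ion on the open α face, and water would open it trans-diaxially at C8 to give the bromohydrin F5 (9α-Br, 8β-OH). K2CO3 in MeOH then closes the ring by backside displacement of bromide at C9 and gives the 8β,9β-epoxide 24, where the route is rejoined.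

Step 20. The primary C16 hydroxyl (six-membered ether) or water may open the epoxide in competition with the tertiary C13 hydroxyl, and the protonated epoxy ketone may undergo an acyl shift. The fallback acylates O16 before any epoxide exists and sets out from 22. Johnson–Lemieux cleavage (OsO4 cat., NaIO4, 2,6-lutidine, dioxane/H2O) of the terminal alkene gives the enone aldehyde F6. Aqueous TsOH removes the ketal to give the hydroxy lactol F7, and TEMPO/PhI(OAc)2 oxidises it to the hydroxy lactone F8. Luche reduction gives the 7β-alcohol F9. VO(acac)2/t-BuOOH then gives the epoxide F10, which only the C13 hydroxyl can open (spontaneously or with camphorsulfonic acid) to give the spiro ether diol F11. Dess–Martin oxidation of the C7 alcohol gives 29.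

**Further compounds**

F1 | step 5 | methyl 2-{[(1S,6S)-1,3-dimethyl-2-oxo-6-(prop-1-en-2-yl)cyclohex-3-en-1-yl]methyl}prop-2-enoate | CC1=CC[C@@H](C(C)=C)[C@](C)(CC(=C)C(=O)OC)C1=O
F2 | step 5 | methyl 9-oxo-11-nordrim-7-ene-2-carboxylate (C2 epimers) | CC1(C)CC(C(=O)OC)C[C@@]2(C)[C@H]1CC=C(C)C2=O
F3 | step 5 | 9-oxo-11-nordrim-7-ene-2-carboxylic acid (C2 epimers) | CC1(C)CC(C(=O)O)C[C@@]2(C)[C@H]1CC=C(C)C2=O
F4 | step 5 | 2-thioxopyridin-1(2H)-yl 9-oxo-11-nordrim-7-ene-2-carboxylate | CC1(C)CC(C(=O)ON3C=CC=CC3=S)C[C@@]2(C)[C@H]1CC=C(C)C2=O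
F5 | step 17 | 9α-bromo-9-{2-[(4S)-4-allyl-2,2-dimethyl-1,3-dioxolan-4-yl]ethyl}-11-nordrimane-7β,8β-diol | CC1(C)CCC[C@@]2(C)[C@H]1C[C@H](O)[C@](C)(O)[C@]2(Br)CC[C@]1(CC=C)COC(C)(C)O1
F6 | step 20 | 9-{2-[(4S)-2,2-dimethyl-4-(2-oxoethyl)-1,3-dioxolan-4-yl]ethyl}-11-nordrim-8-en-7-one | CC1(C)CCC[C@@]2(C)[C@H]1CC(=O)C(C)=C2CC[C@]1(CC=O)COC(C)(C)O1
F7 | step 20 | 9-[2-(3,5-dihydroxyoxolan-3-yl)ethyl]-11-nordrim-8-en-7-one (C15 anomers) | CC1(C)CCC[C@@]2(C)[C@H]1CC(=O)C(C)=C2CC[C@@]1(O)COC(O)C1
F8 | step 20 | 13-hydroxy-7-oxolabd-8-en-15,16-olide | CC1(C)CCC[C@@]2(C)[C@H]1CC(=O)C(C)=C2CC[C@@]1(O)COC(=O)C1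
F9 | step 20 | 7β,13-dihydroxylabd-8-en-15,16-olide | CC1(C)CCC[C@@]2(C)[C@H]1C[C@H](O)C(C)=C2CC[C@@]1(O)COC(=O)C1
F10 | step 20 | 8β,9β-epoxy-7β,13-dihydroxylabdan-15,16-olide | CC1(C)CCC[C@@]2(C)[C@H]1C[C@H](O)[C@]3(C)O[C@@]32CC[C@@]1(O)COC(=O)C1
F11 | step 20 | (13S)-9α,13-epoxy-7β,8β-dihydroxylabdan-15,16-olide | CC1(C)CCC[C@@]2(C)[C@H]1C[C@H](O)[C@](C)(O)[C@]21CC[C@]2(COC(=O)C2)O1
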